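**Plan**

1. Retrosynthesis: the lactone is cut at O2–C3 and at C1–C8a together, so that the whole O–C(=O) unit leaves as CO2 and an open-chain 5-alkylresorcinol with a mesylate at the future C3 remains (14). The chain is then cut next to that carbon (epoxide opening), at the aryl–CH2 bond (aryl Grignard plus epichlorohydrin) and next to the ethyl carbinol (Grignard plus epoxybutane).
2. Forward: chain fragment 5 and aryl epoxide 10 are each made in two steps and joined by a Grignard epoxide opening (step 5). Mesylation and global hydrogenolysis follow, and the only ring to be made, the δ-lactone, arises in the last step.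
3. Enabling feature: C1 sits on aromatic C8a, which is ortho to the C8 hydroxyl and para to the C6 hydroxyl of the resorcinol ring (the innate Kolbe–Schmitt carbon). A carboxylate there lies at 6-exo-tet distance from C3, so CO2 can be inserted between the C8a–H bond and a C3–O sulfonate bond.
4. Stereochemistry: the side-chain carbinol (S) comes from (S)-1,2-epoxybutane. C3 (R) comes from (R)-epichlorohydrin by way of the (2S)-mesylate, which is inverted by SN2 in the key step.

Key step: step 8

Remark: 1,3-bis(benzyloxy)-5-bromobenzene (6) is taken as a purchased material (otherwise one benzylation from 5-bromoresorcinol). Ring atoms are numbered as in isochroman-1-one (C1 carbonyl, O2, C3, C4, C4a, C5 to C8, C8a).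

**Route**

Step 1
Reactants: 1 1-bromo-6-chlorohexane; 2 (S)-1,2-epoxybutane
Product: 4 (S)-10-chlorodecan-3-ol, via Grignard reagent 3 (not isolated)
Conditions: 1, Mg, THF, 25–35 °C; then CuI (10 mol%), 2, THF, −30 → 0 °C; aq. NH4Cl
Reagents that add atoms: none
Why: Magnesium inserts into the C–Br bond far faster than into the C–Cl bond, and the CuI-catalyzed Grignard opening of a terminal epoxide (SN2 at the unsubstituted carbon) leaves the C–O stereocenter of 2 untouched, so the (S) carbinol of the target is taken over from the chiral pool.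

Step 2
Reactants: 4 (S)-10-chlorodecan-3-ol
Product: 5 benzyl (S)-10-chlorodecan-3-yl ether
Conditions: NaH, BnBr, THF–DMF, 0 °C → rt
Reagents that add atoms: benzyl bromide, BrCc1ccccc1
Why: Williamson ether synthesis, in which the alkoxide reacts with benzyl bromide far faster than with the remote primary chloride; the benzyl ether is chosen because it leaves together with the two aryl benzyl ethers in step 7.

Step 3
Reactants: 6 1,3-bis(benzyloxy)-5-bromobenzene; 7 (R)-epichlorohydrin
Product: 9 (R)-1-[3,5-bis(benzyloxy)phenyl]-3-chloropropan-2-ol, via aryl Grignard reagent 8 (not isolated)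
Conditions: 6, Mg, I2 (cat.), THF, reflux; then CuI (10 mol%), 7, THF, −40 → −20 °C; aq. NH4Cl
Reagents that add atoms: none
Why: The CuI-catalyzed Grignard opening of epichlorohydrin occurs at the epoxide CH2 and not at the C–Cl carbon at low temperature, the stereocenter is not touched, and the (R) configuration of 7 is carried into chlorohydrin 9.

Step 4
Reactants: 9 (R)-1-[3,5-bis(benzyloxy)phenyl]-3-chloropropan-2-ol
Product: 10 (R)-2-[3,5-bis(benzyloxy)benzyl]oxirane
Conditions: NaOH (powdered), Et2O, rt
Reagents that add atoms: none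
Why: Intramolecular Williamson closure (3-exo-tet) of the chlorohydrin alkoxide moves the epoxide to the other end of the three-carbon unit without touching the stereocenter.

Step 5
Reactants: 5 benzyl (S)-10-chlorodecan-3-yl ether; 10 (R)-2-[3,5-bis(benzyloxy)benzyl]oxirane
Product: 12 (2S,11S)-11-(benzyloxy)-1-[3,5-bis(benzyloxy)phenyl]tridecan-2-ol, via alkyl Grignard reagent 11 (not isolated)
Conditions: 5, Mg, I2 (cat.), THF, reflux; then CuI (10 mol%), 10, THF, −30 → 0 °C; aq. NH4Cl
Reagents that add atoms: none
Why: Grignard formation from the primary chloride followed by CuI-catalyzed SN2 opening of the terminal epoxide at its CH2 joins the two fragments and leaves the C–O stereocenter untouched, so the (R)-epoxide gives the (2S)-alcohol (the descriptor changes only through the priority rules).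

Step 6
Reactants: 12 (2S,11S)-11-(benzyloxy)-1-[3,5-bis(benzyloxy)phenyl]tridecan-2-ol
Product: 13 (2S,11S)-11-(benzyloxy)-1-[3,5-bis(benzyloxy)phenyl]tridecan-2-yl methanesulfonate
Conditions: MsCl, Et3N, CH2Cl2, 0 °C
Reagents that add atoms: methanesulfonyl chloride, CS(=O)(=O)Cl
Why: Sulfonylation of the only free hydroxyl forms the O–S bond without touching the C–O bond, so C2 stays (S) and becomes the electrophile for the key step.

Step 7
Reactants: 13 (2S,11S)-11-(benzyloxy)-1-[3,5-bis(benzyloxy)phenyl]tridecan-2-yl methanesulfonate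
Product: 14 (2S,11S)-1-(3,5-dihydroxyphenyl)-11-hydroxytridecan-2-yl methanesulfonate
Conditions: H2 (1 atm), Pd(OH)2/C, EtOAc–THF, rt; filtered, concentrated cold and used at once
Reagents that add atoms: none
Why: Catalytic hydrogenolysis cleaves the two aryl benzyl ethers and the alkyl benzyl ether to toluene, while an alkyl methanesulfonate is inert to H2 on palladium in a neutral aprotic solvent.

Step 8
Reactants: 14 (2S,11S)-1-(3,5-dihydroxyphenyl)-11-hydroxytridecan-2-yl methanesulfonate
Product: 16 (3R)-6,8-dihydroxy-3-[(9S)-9-hydroxyundecyl]-3,4-dihydro-1H-isochromen-1-one, via cesium carboxylate 15 (not isolated)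
Conditions: Cs2CO3 (3 equiv), CO2 (5 bar), dry DMF (0.02 M), 25 °C then 65 °C; 1 M HCl work-up
Reagents that add atoms: carbon dioxide, O=C=O
Why: Proposed new method: the cesium resorcinolate of 14 should be C-carboxylated reversibly by CO2 at the ring carbon that is ortho to the side chain, ortho to one phenol oxygen and para to the other (both such carbons are equivalent by the symmetry of the 5-substituted resorcinol), and the cesium carboxylate 15 so formed should then displace the secondary mesylate in an intramolecular SN2 reaction, so that CO2 is stitched between an aryl C–H bond and a C–O bond. The closest known reaction types are the Kolbe–Schmitt and methyl magnesium carbonate carboxylations of resorcinols and the displacement of secondary sulfonates by cesium carboxylates with inversion; their union in one flask on a phenol that carries a tethered sulfonate is the new element. The δ-lactone ring closes in the 6-exo-tet mode. C3 is the only stereocenter touched, and it is set as (3R) by clean inversion of the (2S)-mesylate, whose configuration derives from (R)-epichlorohydrin; the remote (S)-carbinol is a spectator, since its cesium alkyl carbonate forms reversibly and has no electrophile within reach. The step needs regioselectivity between the carbon flanked by the two hydroxyls and the carbon next to the side chain, and substitution in preference to elimination toward the styrene. The first should be secured because only the carboxylate next to the side chain can reach the sulfonate, so the irreversible lactonization drains the reversible carboxylation equilibrium; the second by the weakly basic hydrogencarbonate medium, high dilution and the six-membered transition state.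

**Compound list**

1 | 1-bromo-6-chlorohexane | ClCCCCCCBr | starting material
2 | (S)-1,2-epoxybutane | CC[C@H]1CO1 | starting material
3 | 6-chlorohexylmagnesium bromide | ClCCCCCC[Mg]Br | intermediate (not isolated)
4 | (S)-10-chlorodecan-3-ol | CC[C@H](O)CCCCCCCCl | intermediate
5 | benzyl (S)-10-chlorodecan-3-yl ether | CC[C@H](OCc1ccccc1)CCCCCCCCl | intermediate
6 | 1,3-bis(benzyloxy)-5-bromobenzene | Brc1cc(OCc2ccccc2)cc(OCc2ccccc2)c1 | starting material
7 | (R)-epichlorohydrin | ClC[C@H]1CO1 | starting material
8 | 3,5-bis(benzyloxy)phenylmagnesium bromide | Br[Mg]c1cc(OCc2ccccc2)cc(OCc2ccccc2)c1 | intermediate (not isolated)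
9 | (R)-1-[3,5-bis(benzyloxy)phenyl]-3-chloropropan-2-ol | ClC[C@H](O)Cc1cc(OCc2ccccc2)cc(OCc2ccccc2)c1 | intermediate
10 | (R)-2-[3,5-bis(benzyloxy)benzyl]oxirane | C1[C@H](O1)Cc2cc(OCc3ccccc3)cc(OCc3ccccc3)c2 | intermediate
11 | [(8S)-8-(benzyloxy)decyl]magnesium chloride | CC[C@H](OCc1ccccc1)CCCCCCC[Mg]Cl | intermediate (not isolated)
12 | (2S,11S)-11-(benzyloxy)-1-[3,5-bis(benzyloxy)phenyl]tridecan-2-ol | CC[C@H](OCc1ccccc1)CCCCCCCC[C@H](O)Cc1cc(OCc2ccccc2)cc(OCc2ccccc2)c1 | intermediate
13 | (2S,11S)-11-(benzyloxy)-1-[3,5-bis(benzyloxy)phenyl]tridecan-2-yl methanesulfonate | CC[C@H](OCc1ccccc1)CCCCCCCC[C@H](OS(C)(=O)=O)Cc1cc(OCc2ccccc2)cc(OCc2ccccc2)c1 | intermediate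
14 | (2S,11S)-1-(3,5-dihydroxyphenyl)-11-hydroxytridecan-2-yl methanesulfonate | CC[C@H](O)CCCCCCCC[C@H](OS(C)(=O)=O)Cc1cc(O)cc(O)c1 | intermediate
15 | cesium 2,4-dihydroxy-6-[(2S,11S)-11-hydroxy-2-(methanesulfonyloxy)tridecyl]benzoate | CC[C@H](O)CCCCCCCC[C@H](OS(C)(=O)=O)Cc1cc(O)cc(O)c1C(=O)[O-].[Cs+] | intermediate (not isolated)
16 | (3R)-6,8-dihydroxy-3-[(9S)-9-hydroxyundecyl]-3,4-dihydro-1H-isochromen-1-one | CC[C@H](O)CCCCCCCC[C@@H]1Cc2cc(O)cc(O)c2C(=O)O1 | target

**Totals**

Total step count: 8.
Longest linear sequence: 6 steps (steps 1, 2, 5, 6, 7, 8; the aryl branch 3, 4, 5, 6, 7, 8 is equally long).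

**Steps most likely to fail**

Step 8 (proposed new method). Carboxylation may stall at the carbon between the two hydroxyls without returning, the sulfonate may be lost by base-induced elimination before a carboxylate is in place, or intermolecular O-alkylation may compete. The fallback uses known chemistry, with CO in place of CO2 and the C3–O bond kept after a separate inversion. It sets out from mesylate 13. Displacement with CsOAc and 18-crown-6 in toluene at 80 °C should give, with inversion, (2R,11S)-11-(benzyloxy)-1-[3,5-bis(benzyloxy)phenyl]tridecan-2-yl acetate F1. Methanolysis (K2CO3, MeOH, rt) gives (2R,11S)-11-(benzyloxy)-1-[3,5-bis(benzyloxy)phenyl]tridecan-2-ol F2, the C2 epimer of 12. NBS in MeCN at 0 °C brominates the ring carbon ortho to the side chain and para to a benzyloxy group, giving (2R,11S)-11-(benzyloxy)-1-[3,5-bis(benzyloxy)-2-bromophenyl]tridecan-2-ol F3. Intramolecular alkoxycarbonylation (Pd(OAc)2, Xantphos, CO 1 atm, Et3N, toluene, 100 °C) closes the lactone with retention at C3 to (3R)-6,8-bis(benzyloxy)-3-[(9S)-9-(benzyloxy)undecyl]-3,4-dihydro-1H-isochromen-1-one F4. Hydrogenolysis (H2, Pd(OH)2/C, EtOAc) comes back to the route at target 16.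

Step 5. Magnesium insertion into the primary chloride may be sluggish or accompanied by homocoupling, and magnesium halide may open or rearrange the epoxide before the organocopper species does. The fallback replaces the Grignard reagent by a sulfone-stabilized carbanion and sets out from chloride 5. PhSO2Na with NaI (cat.) in DMF at 80 °C gives {[(8S)-8-(benzyloxy)decyl]sulfonyl}benzene F5. Deprotonation (n-BuLi, THF, −78 °C) and opening of epoxide 10 in the presence of BF3·OEt2 gives (2R,11S)-11-(benzyloxy)-1-[3,5-bis(benzyloxy)phenyl]-4-(phenylsulfonyl)tridecan-2-ol F6, a mixture at the sulfonyl-bearing carbon. C2 is spatially as in 12; the descriptor differs only because the sulfonyl group raises the priority of C3. Reductive desulfonylation (Na(Hg), Na2HPO4, MeOH–THF, −20 °C) comes back to the route at alcohol 12.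

Step 7. Cleavage of the secondary alkyl benzyl ether may be slow, and during the long exposure the sulfonate may be lost by solvolysis or elimination. The fallback postpones that cleavage until the sulfonate has been consumed and sets out from mesylate 13. A short hydrogenolysis (H2 1 atm, Pd/C, EtOAc, rt, stopped once the two fast-reacting aryl benzyl ethers are gone) gives (2S,11S)-11-(benzyloxy)-1-(3,5-dihydroxyphenyl)tridecan-2-yl methanesulfonate F7. The conditions of step 8 then give (3R)-3-[(9S)-9-(benzyloxy)undecyl]-6,8-dihydroxy-3,4-dihydro-1H-isochromen-1-one F8. Hydrogenolysis of the remaining ether (H2, Pd(OH)2/C, EtOAc–MeOH) comes back to the route at target 16.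

**Further compounds**

F1 | step 8 | (2R,11S)-11-(benzyloxy)-1-[3,5-bis(benzyloxy)phenyl]tridecan-2-yl acetate | CC[C@H](OCc1ccccc1)CCCCCCCC[C@@H](OC(C)=O)Cc1cc(OCc2ccccc2)cc(OCc2ccccc2)c1
F2 | step 8 | (2R,11S)-11-(benzyloxy)-1-[3,5-bis(benzyloxy)phenyl]tridecan-2-ol | CC[C@H](OCc1ccccc1)CCCCCCCC[C@@H](O)Cc1cc(OCc2ccccc2)cc(OCc2ccccc2)c1
F3 | step 8 | (2R,11S)-11-(benzyloxy)-1-[3,5-bis(benzyloxy)-2-bromophenyl]tridecan-2-ol | CC[C@H](OCc1ccccc1)CCCCCCCC[C@@H](O)Cc1cc(OCc2ccccc2)cc(OCc2ccccc2)c1Br
F4 | step 8 | (3R)-6,8-bis(benzyloxy)-3-[(9S)-9-(benzyloxy)undecyl]-3,4-dihydro-1H-isochromen-1-one | CC[C@H](OCc1ccccc1)CCCCCCCC[C@@H]1Cc2cc(OCc3ccccc3)cc(OCc3ccccc3)c2C(=O)O1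
F5 | step 5 | {[(8S)-8-(benzyloxy)decyl]sulfonyl}benzene | CC[C@H](OCc1ccccc1)CCCCCCCS(=O)(=O)c1ccccc1
F6 | step 5 | (2R,11S)-11-(benzyloxy)-1-[3,5-bis(benzyloxy)phenyl]-4-(phenylsulfonyl)tridecan-2-ol | CC[C@H](OCc1ccccc1)CCCCCCC(S(=O)(=O)c1ccccc1)C[C@H](O)Cc1cc(OCc2ccccc2)cc(OCc2ccccc2)c1
F7 | step 7 | (2S,11S)-11-(benzyloxy)-1-(3,5-dihydroxyphenyl)tridecan-2-yl methanesulfonate | CC[C@H](OCc1ccccc1)CCCCCCCC[C@H](OS(C)(=O)=O)Cc1cc(O)cc(O)c1
F8 | step 7 | (3R)-3-[(9S)-9-(benzyloxy)undecyl]-6,8-dihydroxy-3,4-dihydro-1H-isochromen-1-one | CC[C@H](OCc1ccccc1)CCCCCCCC[C@@H]1Cc2cc(O)cc(O)c2C(=O)O1
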